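## Structural features

Borregomycin E (10) is a flat, achiral indolo[2,3-a]carbazole of five fused aromatic rings: chlorobenzene ring A (C1–C4, C4a, C12a), pyrrole ring B (N12), central benzene ring C (C4b, C5, C6, C6a, C11a, C11b), pyrrole ring D (N11) and chlorobenzene ring E (C6b, C7–C10, C10a). A twofold axis runs through the midpoints of C5–C6 and C11a–C11b, and there is no stereocentre, so no configuration has to be set or protected. Ring C is hexasubstituted: methoxy groups on the neighbouring carbons C5 and C6, the two biaryl bonds C4a–C4b and C6a–C6b, and the two nitrogens on the neighbouring carbons C11a and C11b. The chlorines stand at C2 and C9, each para to a biaryl bond and meta to a nitrogen. The sensitive points are the two aryl C–Cl bonds, which must survive every low-valent metal step, and the electron-rich free N–H units, which are prone to oxidation and N-arylation and are best unveiled last. The methyl ethers only exclude strong Lewis acids. The real difficulty is regiochemical: ring C must be loaded so that the nitrogens end up adjacent and the chlorines at C2 and C9. The key step uses the fact that each nitrogen is a one-atom bridge between ring C and an outer ring (N12 joins C11b to C12a, N11 joins C11a to C10a); without the nitrogens the skeleton is a para-terphenyl whose four bridging positions can carry halogens.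

## Logic of the disconnections

10 ⇒ 9. The two N–H bonds are traced back to N–CO2tBu bonds. The nitrogen that is brought in needs an acyl group that makes it a competent coupling partner and stops it after two arylations, and this carbamate is the one that leaves with acid alone. Nothing is gained in skeleton, but the reactive N–H units stay masked until the end. The forward step must cleave two carbamates without touching C–Cl or O–CH3.

9 ⇒ 6 + two molecules of 7. The four bonds N12–C11b, N12–C12a, N11–C11a and N11–C10a are cut. This opens rings B and D at once and reduces the pentacycle to a symmetrical terphenyl with four bromides, while both nitrogens come from one simple reagent. The forward step must achieve four C–N couplings at C–Br with no participation of C–Cl, each nitrogen must join one outer and one inner carbon, and the second ring closure must tolerate a crowded bay.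

6 ⇒ 5. The two C–Br bonds on ring C (the future C11a and C11b) are cut. These are the only free positions of ring C and each is para to a methoxy group, so electrophilic bromination can install them late. The gain is that the inner halogens are absent during the cross-coupling, where they would compete. The forward step must brominate twice on ring C, next to bulky aryl groups, and leave the outer rings alone.

5 ⇒ 3 + two molecules of 4. The two biaryl bonds (future C4a–C4b and C6a–C6b) are cut. A central bis-nucleophile and two identical outer electrophiles use the twofold symmetry, and 4 carries three halogens of graded reactivity that fix bromine ortho and chlorine para to the new bond. The forward step must couple at the iodide only.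

3 ⇒ 1 (through 2). The two C–B bonds are cut. Each methoxy group directs metalation to its own free ortho position, so both boron atoms can be placed in one operation on a commodity arene. The forward step needs complete double metalation and efficient double borylation.

## Other disconnections considered

Alternative 1: The cut is N12–C11b and C4a–C4b, that is ring B alone, with ring C supplied as an aryne.
- Forward step: CsF releases the aryne from 2,3-dimethoxy-5,6-bis(trimethylsilyl)phenyl triflate A2. The amino group of 5-chloro-2-iodoaniline A3 adds to the aryne carbon remote from methoxy and next to the remaining silyl group. Pd(OAc)2 with PCy3 then closes the C–I bond onto the neighbouring ring C carbon to give the carbazole A1.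
- In favour: the C–N bond forms without a metal, at a position fixed by two cooperating effects (inductive pull of methoxy, aryne distortion by silicon). The silyl group left at C11a is a handle for N11.
- Against: A1 holds only rings A, B and C. Rings D and E need a second campaign (ipso-halogenation at C11a, N-arylation, closure of C6a–C6b next to a methoxy group) with N12–H protected. A2 itself needs several steps, and the twofold symmetry of 10 is not used.
- Comparison: on structure the chosen plan closes both pyrrole rings in one operation from a symmetrical precursor. On mechanism Alternative 1 is the better on chemoselectivity, since its palladium step meets one C–I bond rather than four C–Br bonds beside two C–Cl bonds, and it has no crowded final C–N closure. On step economy the chosen plan is clearly shorter.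

Alternative 2: The cut is C4b–C11b, C6a–C11a and C5–C6, so ring C is assembled from three alkynes and rings B and D close as a consequence.
- Forward step: RhCl(PPh3)3 converts the triyne A5 through a rhodacyclopentadiene and insertion of the third alkyne into the bis(N-mesyl) indolocarbazole A4.
- In favour: three C–C bonds and three rings form in one isomerisation with no by-product. On bonds formed per step and atom economy this key step is better than the chosen one, which sets free four equivalents of bromide. Every substituent of ring C is fixed by the tethers, which equals the chosen plan on regiocontrol. The C–Cl bonds are not at risk with the rhodium catalyst, which is at least equal.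
- Against: A5 combines two sensitive and rarely made functions, an N–C≡C–N ynediamide and two aryl methoxyalkynes that hydrolyse easily. Building it would take more steps than the whole chosen route. Electron-rich ynol ethers are poorly precedented partners in this cyclotrimerisation. The methanesulfonyl groups need harsher removal than Boc.
- Comparison: the key step is the more elegant, but the route as a whole is longer and rests on a fragile precursor, whereas the chosen plan moves through robust aryl halides.

Alternative 3: The cut is C5–C6 only, so ring C is closed last between the two oxygen-bearing carbons.
- Forward step: a triazolylidene carbene adds to one formyl group of the di-Boc biindole dialdehyde A7. The acyl anion equivalent attacks the other formyl carbon, and the acyloin tautomerises to the aromatic diol A6. Double O-methylation would then give 9, followed by the same acid deprotection as in the chosen plan.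
- In favour: it is metal-free, so the C–Cl bonds never meet zerovalent palladium, which is better on that point. Both oxygens arrive in the right place and oxidation state, aromatisation drives the closure, and the symmetry is used equally well.
- Against: A6 is an electron-rich catechol open to air oxidation and costs an extra methylation step. A7 requires a 2,2'-biindole to be made, protected and formylated twice. The two Boc groups twist the biindole and hold the formyl groups apart, 3-formylindoles are weak electrophiles, and Boc may be lost under the basic carbene conditions.
- Comparison: on structure the two plans are equal, since both must fit two Boc groups into the N11/N12 bay and both pass through 9. On mechanism the carbene route avoids all halogen selectivity. On step economy the chosen plan is shorter by several steps.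

Key step: step 4

Remark 1: the constitution of 6 and 9 was checked against 10 atom by atom and needs no change. Bromine ortho and chlorine para to each biaryl bond map onto N11/N12 and C9/C2. The only design choice added is the bis(pinacol) boronate 3 as an isolable, purifiable boron partner.

Remark 2: 5 and 6 have hindered biaryl axes and may exist as slowly interconverting syn and anti rotamers. Both converge in step 4, so each is treated as one compound.

## Route

Step 1
Reactants: 1 veratrole (1,2-dimethoxybenzene)
Product: 3 2,2'-(2,3-dimethoxy-1,4-phenylene)bis(4,4,5,5-tetramethyl-1,3,2-dioxaborolane), via 3,6-dilithioveratrole 2 (not isolated)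
Conditions: n-BuLi (2.5 equiv), TMEDA (2.5 equiv), Et2O–hexane, 0 °C → 35 °C; then iPrOBpin (3 equiv), −78 °C → rt; aq. HCl (1 M) work-up
Reagents that add atoms: 2-isopropoxy-4,4,5,5-tetramethyl-1,3,2-dioxaborolane (iPrOBpin), CC(C)OB1OC(C)(C)C(C)(C)O1
Why: Directed ortho-metalation: each methoxy group steers n-BuLi/TMEDA to its own free ortho position, so the second lithium enters at C6 and not beside the first. Electrophilic borylation of the dianion with the borate ester then places boron on both carbons.

Step 2
Reactants: 3 2,2'-(2,3-dimethoxy-1,4-phenylene)bis(4,4,5,5-tetramethyl-1,3,2-dioxaborolane); 4 2-bromo-4-chloro-1-iodobenzene (2.2 equiv)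
Product: 5 1,4-bis(2-bromo-4-chlorophenyl)-2,3-dimethoxybenzene
Conditions: Pd(PPh3)4 (5 mol%), aq. Na2CO3 (2 M), toluene–EtOH, 80 °C
Reagents that add atoms: none
Why: Twofold Suzuki–Miyaura coupling. Zerovalent palladium inserts into C–I far faster than into C–Br or C–Cl, so with Pd(PPh3)4 at moderate temperature only the iodide of 4 should react and each new biaryl keeps its ortho bromine and para chlorine.

Step 3
Reactants: 5 1,4-bis(2-bromo-4-chlorophenyl)-2,3-dimethoxybenzene
Product: 6 1,2-dibromo-3,6-bis(2-bromo-4-chlorophenyl)-4,5-dimethoxybenzene
Conditions: NBS (2.3 equiv), MeCN–TFA, rt → 50 °C, dark
Reagents that add atoms: N-bromosuccinimide (NBS), O=C1CCC(=O)N1Br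
Why: Electrophilic aromatic bromination. The only two C–H bonds of the central ring are each para to a methoxy group, while the outer rings are deactivated by bromine and chlorine, so both bromines should enter ring C. Acid activation of NBS offsets the crowding next to the aryl groups.

Step 4
Reactants: 6 1,2-dibromo-3,6-bis(2-bromo-4-chlorophenyl)-4,5-dimethoxybenzene; 7 tert-butyl carbamate (2.4 equiv)
Product: 9 di-tert-butyl 2,9-dichloro-5,6-dimethoxyindolo[2,3-a]carbazole-11,12-dicarboxylate, via mono-annulated N-Boc bromocarbazole 8 (not isolated)
Conditions: Pd2(dba)3 (5 mol%), Xantphos (12 mol%), Cs2CO3 (6 equiv), 1,4-dioxane, 100 °C, argon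
Reagents that add atoms: none
Why: Zerovalent palladium carrying Xantphos inserts into a C–Br bond (most readily an outer one), the caesium salt of 7 replaces bromide on divalent palladium, and C–N reductive elimination gives an N-aryl carbamate whose N–H lies across the biaryl axis from the inner C–Br bond. A second oxidative addition there, deprotonation and reductive elimination from a six-membered azapalladacycle close the five-membered pyrrole ring B (intramolecular C(sp2)–N coupling) and give 8; the same two events on the other half close ring D in the same mode. The closest known reaction type is the double N-arylation of carbamates or primary amines with 2,2'-dihalobiaryls to carbazoles (a tandem inter- and intramolecular Buchwald–Hartwig coupling), here run twice on one terphenyl. No stereocentre is formed, and the rotamers of 6 converge because both axes become part of planar rings. The step needs C–Br over C–Cl chemoselectivity, which rests on the weaker C–Br bond and on a Pd2(dba)3/Xantphos catalyst that does not readily insert into unactivated aryl chlorides at 100 °C. It also needs each nitrogen to join one outer and one inner carbon: only that pair closes a five-membered ring, since bridging the two inner bromides would require a three-membered ring and the distal pairs cannot reach each other. The adjacency of the nitrogens at C11a and C11b is inherited from step 3, where the methoxy groups at C5 and C6 left no other place for the inner bromines. The wide bite angle of Xantphos is chosen to speed the last, crowded reductive elimination that places the second carbamate next to the first.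

Step 5
Reactants: 9 di-tert-butyl 2,9-dichloro-5,6-dimethoxyindolo[2,3-a]carbazole-11,12-dicarboxylate
Product: 10 borregomycin E (2,9-dichloro-5,6-dimethoxy-11,12-dihydroindolo[2,3-a]carbazole)
Conditions: TFA–CH2Cl2 (1:4), 0 °C → rt, argon sweep; aq. NaHCO3
Reagents that add atoms: none
Why: Acidolysis of the two tert-butyl carbamates (protonation, loss of the tert-butyl cation as isobutene, decarboxylation). Carbamates on carbazole-type nitrogen are especially labile and the strain between the neighbouring Boc groups is released, while aryl chlorides and methyl ethers are inert to TFA.

## Compound list

1 | veratrole (1,2-dimethoxybenzene) | COc1ccccc1OC | starting material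
2 | 3,6-dilithio-1,2-dimethoxybenzene (3,6-dilithioveratrole, not isolated) | COc1c([Li])ccc([Li])c1OC | intermediate
3 | 2,2'-(2,3-dimethoxy-1,4-phenylene)bis(4,4,5,5-tetramethyl-1,3,2-dioxaborolane) | COc1c(B2OC(C)(C)C(C)(C)O2)ccc(B2OC(C)(C)C(C)(C)O2)c1OC | intermediate
4 | 2-bromo-4-chloro-1-iodobenzene | Clc1ccc(I)c(Br)c1 | starting material
5 | 1,4-bis(2-bromo-4-chlorophenyl)-2,3-dimethoxybenzene | COc1c(OC)c(-c2ccc(Cl)cc2Br)ccc1-c1ccc(Cl)cc1Br | intermediate
6 | 1,2-dibromo-3,6-bis(2-bromo-4-chlorophenyl)-4,5-dimethoxybenzene | COc1c(OC)c(-c2ccc(Cl)cc2Br)c(Br)c(Br)c1-c1ccc(Cl)cc1Br | intermediate
7 | tert-butyl carbamate | CC(C)(C)OC(N)=O | starting material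
8 | tert-butyl 1-bromo-2-(2-bromo-4-chlorophenyl)-7-chloro-3,4-dimethoxy-9H-carbazole-9-carboxylate (mono-annulated N-Boc bromocarbazole, not isolated) | COc1c(OC)c(-c2ccc(Cl)cc2Br)c(Br)c2n(C(=O)OC(C)(C)C)c3cc(Cl)ccc3c12 | intermediate
9 | di-tert-butyl 2,9-dichloro-5,6-dimethoxyindolo[2,3-a]carbazole-11,12-dicarboxylate | COc1c(OC)c2c3ccc(Cl)cc3n(C(=O)OC(C)(C)C)c2c2n(C(=O)OC(C)(C)C)c3cc(Cl)ccc3c12 | intermediate
10 | borregomycin E (2,9-dichloro-5,6-dimethoxy-11,12-dihydroindolo[2,3-a]carbazole) | COc1c(OC)c2c3ccc(Cl)cc3[nH]c2c2[nH]c3cc(Cl)ccc3c12 | target

## Step count and least certain steps

Total step count: 5. Longest linear sequence: 5 steps (1 → 3 → 5 → 6 → 9 → 10); 4 and 7 enter as purchased partners.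

**Step 4 (key step).**
- Risk: the sequence may stall after the first annulation, because the last reductive elimination must force a second carbamate into the N11/N12 bay beside the first. The crowded inner C–Br bond may then be lost by hydrodebromination. Premature loss of a strained Boc group under hot Cs2CO3 would expose an N–H that can be arylated intermolecularly, and slow insertion into C–Cl could set in late. Partial Boc loss without further reaction is harmless, since step 5 converges all such material on 10.
- Fallback: this changes the nitrogen source from an amidate to an amine and the protecting group from acyl to benzyl. It sets out from 6, which is coupled with 2,4-dimethoxybenzylamine (COc1ccc(CN)c(OC)c1; Pd2(dba)3, rac-BINAP, NaOtBu, toluene, 100 °C) in the established double N-arylation of primary amines. This should give 2,9-dichloro-11,12-bis(2,4-dimethoxybenzyl)-5,6-dimethoxy-11,12-dihydroindolo[2,3-a]carbazole F1. The amine is the stronger nucleophile, the benzylic sp3 carbons bend out of the bay more easily, and no base-labile group is present. Cleavage of both benzyl groups with TFA and anisole at 60 °C comes back to the route at 10.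

**Step 3.**
- Risk: the second bromination may be incomplete, because the first bromine deactivates and crowds the neighbouring position and the doubly flanked methoxy groups are twisted out of conjugation. Forcing conditions could then start substitution on an outer ring.
- Fallback: the ring C bromines are installed before the biaryl bonds, setting out from 1.
  - NBS (MeCN, rt) should give 1,2-dibromo-4,5-dimethoxybenzene F2, a well-established bromination.
  - TMPMgCl·LiCl (THF, −20 °C) removes the proton flanked by methoxy and bromine to give (2,3-dibromo-5,6-dimethoxyphenyl)magnesium chloride F3, which iodine converts into 1,2-dibromo-3-iodo-4,5-dimethoxybenzene F4.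
  - A second cycle through (2,3-dibromo-4-iodo-5,6-dimethoxyphenyl)magnesium chloride F5 gives 1,2-dibromo-3,6-diiodo-4,5-dimethoxybenzene F6.
  - An iodide-selective Suzuki–Miyaura coupling of F6 with two equivalents of commercial (2-bromo-4-chlorophenyl)boronic acid (OB(O)c1ccc(Cl)cc1Br; Pd(PPh3)4, aq. Na2CO3, DME, 80 °C) comes back to the route at 6. This coupling forms hindered biaryl axes and carries its own risk.

**Step 1.**
- Risk: the second metalation may be incomplete, and the electron-rich ortho-methoxy bis-boronate may lose boron by protodeboronation during work-up and chromatography.
- Fallback: the polarity of the cross-coupling is reversed. Setting out from 1, the dianion 2 is generated as before and quenched with iodine (THF, −78 °C → rt) to give 1,4-diiodo-2,3-dimethoxybenzene F7. This is a robust solid that is easily freed from mono-iodide. Suzuki–Miyaura coupling of F7 with two equivalents of (2-bromo-4-chlorophenyl)boronic acid (Pd(PPh3)4, aq. Na2CO3, DME, 80 °C), in which the central C–I bonds react ahead of the C–Br bonds, comes back to the route at 5.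

**Step 2.**
- Risk: iodide-over-bromide selectivity may erode at the temperature needed to transmetalate the ortho-methoxy boronate, which would lead to oligoarylation, and the boronate may be protodeboronated by aqueous base.
- Fallback: boron is replaced by zinc. Setting out from 1, the dianion 2 is transmetalated with ZnCl2 (THF, 0 °C) to (2,3-dimethoxy-1,4-phenylene)bis(zinc chloride) F8. Negishi coupling with 4 (Pd(PPh3)4, THF, rt) comes back to the route at 5. At room temperature only C–I should react, no aqueous base is present, and one isolation is saved.

## Further compounds

F1 | step 4 | 2,9-dichloro-11,12-bis(2,4-dimethoxybenzyl)-5,6-dimethoxy-11,12-dihydroindolo[2,3-a]carbazole | COc1c(OC)c2c3ccc(Cl)cc3n(Cc3ccc(OC)cc3OC)c2c2n(Cc3ccc(OC)cc3OC)c3cc(Cl)ccc3c12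
F2 | step 3 | 1,2-dibromo-4,5-dimethoxybenzene | COc1cc(Br)c(Br)cc1OC
F3 | step 3 | (2,3-dibromo-5,6-dimethoxyphenyl)magnesium chloride | COc1cc(Br)c(Br)c([Mg]Cl)c1OC
F4 | step 3 | 1,2-dibromo-3-iodo-4,5-dimethoxybenzene | COc1cc(Br)c(Br)c(I)c1OC
F5 | step 3 | (2,3-dibromo-4-iodo-5,6-dimethoxyphenyl)magnesium chloride | COc1c(OC)c(I)c(Br)c(Br)c1[Mg]Cl
F6 | step 3 | 1,2-dibromo-3,6-diiodo-4,5-dimethoxybenzene | COc1c(OC)c(I)c(Br)c(Br)c1I
F7 | step 1 | 1,4-diiodo-2,3-dimethoxybenzene | COc1c(I)ccc(I)c1OC
F8 | step 2 | (2,3-dimethoxy-1,4-phenylene)bis(zinc chloride) | COc1c([Zn]Cl)ccc([Zn]Cl)c1OC
A1 | alternative 1 | 7-chloro-3,4-dimethoxy-1-(trimethylsilyl)-9H-carbazole | COc1c(OC)cc([Si](C)(C)C)c2[nH]c3cc(Cl)ccc3c12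
A2 | alternative 1 | 2,3-dimethoxy-5,6-bis(trimethylsilyl)phenyl trifluoromethanesulfonate | COc1cc([Si](C)(C)C)c([Si](C)(C)C)c(OS(=O)(=O)C(F)(F)F)c1OC
A3 | alternative 1 | 5-chloro-2-iodoaniline | Nc1cc(Cl)ccc1I
A4 | alternative 2 | 2,9-dichloro-5,6-dimethoxy-11,12-bis(methylsulfonyl)-11,12-dihydroindolo[2,3-a]carbazole | COc1c(OC)c2c3ccc(Cl)cc3n(S(C)(=O)=O)c2c2n(S(C)(=O)=O)c3cc(Cl)ccc3c12
A5 | alternative 2 | N,N'-(ethyne-1,2-diyl)bis[N-(5-chloro-2-(methoxyethynyl)phenyl)methanesulfonamide] | COC#Cc1ccc(Cl)cc1N(C#CN(c1cc(Cl)ccc1C#COC)S(C)(=O)=O)S(C)(=O)=O
A6 | alternative 3 | di-tert-butyl 2,9-dichloro-5,6-dihydroxyindolo[2,3-a]carbazole-11,12-dicarboxylate | Oc1c(O)c2c3ccc(Cl)cc3n(C(=O)OC(C)(C)C)c2c2n(C(=O)OC(C)(C)C)c3cc(Cl)ccc3c12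
A7 | alternative 3 | di-tert-butyl 6,6'-dichloro-3,3'-diformyl-1H,1'H-2,2'-biindole-1,1'-dicarboxylate | CC(C)(C)OC(=O)n1c(-c2c(C=O)c3ccc(Cl)cc3n2C(=O)OC(C)(C)C)c(C=O)c2ccc(Cl)cc21
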